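## Retrosynthetic overview
1. Disconnect the cyclohexene ring and the quaternary chromonyl-bearing carbon by an intermolecular [4+2] between a 2-(5,7-dihydroxychromon-2-yl)-5-methoxy-1,4-benzoquinone and a 7β-hydroxy-labda-8(17),12Z,14-trienoic acid. This forms three stereocentres in one step with no protecting groups.
2. Make the quinone by oxidative dearomatization (CAN) of the 2',4',5'-trimethoxyphenyl ring of a 5,7-dihydroxyflavone. Make the flavone from phloroacetophenone and 2,4,5-trimethoxybenzaldehyde by Claisen–Schmidt condensation and I2/DMSO cyclodehydrogenation.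
3. Make the diene acid from the resin-derived trienoic acid by C7 oxygenation (Riley oxidation, oxidation to the enone, Luche reduction). The four decalin stereocentres already exist.
4. Ring order: chromone ring, then quinone ring by dearomatization, then the cyclohexene ring by the Diels–Alder step last.

## Assumptions
- The target's CO2H is equatorial (4α) and trans to the C10 methyl, which makes it an 18-oic acid of the 4-epi-communic series. I assume 4-epi-cis-communic acid can be bought or isolated from conifer resin.
- Its ring stereocentres (C4, C5, C9, C10) already match the target.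
- Its Z-configured C12=C13 bond (C11 cis to C14) is what delivers the target relative configuration in the endo Diels–Alder step.

## Route

**Step 1**
Reactants: 1, 4-epi-cis-communic acid (labda-8(17),12Z,14-trien-18-oic acid)
Product: 2, 7α-hydroxy-labda-8(17),12Z,14-trien-18-oic acid
Conditions: SeO2 (0.3 equiv), TBHP (3 equiv), CH2Cl2, 0 °C → rt, 12 h
Reagents that add atoms: selenium dioxide (O=[Se]=O); tert-butyl hydroperoxide (CC(C)(C)OO)
Why: Riley allylic oxidation of the exocyclic methylene. An ene reaction puts Se on C17 and moves the double bond to C7=C8, then a [2,3]-shift places O on C7 to give the 7-hydroxy-8(17)-ene. The new C7 centre (mainly 7α) is erased in Step 2.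

**Step 2**
Reactants: 2
Product: 3, 7-oxo-labda-8(17),12Z,14-trien-18-oic acid
Conditions: MnO2 (15 equiv), CH2Cl2, rt, 6 h
Reagents that add atoms: none
Why: MnO2 oxidation selectively converts the allylic alcohol (either epimer) to the exocyclic enone. The acid, the diene and the non-allylic positions are untouched, and the ketone C7 is not a stereocentre.

**Step 3**
Reactants: 3
Product: 4, 7β-hydroxy-labda-8(17),12Z,14-trien-18-oic acid
Conditions: NaBH4 (2 equiv), CeCl3·7H2O (1.5 equiv), MeOH, –20 °C, 1 h
Reagents that add atoms: none
Why: Luche 1,2-reduction of the α-methylene ketone. Hydride adds axially from the unhindered α face (the axial H-5 and H-9 are small, and the hindered axial C10 methyl is on the β face). This sets the equatorial 7β-OH required by the target.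

**Step 4**
Reactants: 5, 2,4,6-trihydroxyacetophenone; 6, 2,4,5-trimethoxybenzaldehyde
Product: 7, (E)-2',4',6'-trihydroxy-2,4,5-trimethoxychalcone
Conditions: KOH (5 equiv), EtOH–H2O, 25 °C, 72 h; then HCl to pH 3
Reagents that add atoms: none
Why: Claisen–Schmidt aldol condensation. Excess base keeps the phenols as phenolates, and the E-enone forms under thermodynamic control.

**Step 5**
Reactants: 7
Product: 8, 5,7-dihydroxy-2',4',5'-trimethoxyflavone
Conditions: I2 (0.1 equiv), DMSO, 130 °C, 4 h
Reagents that add atoms: none
Why: I2/DMSO oxidative cyclization. The 2'-OH adds to the enone to give the flavanone, which is dehydrogenated to the flavone. This forms the chromone ring.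

**Step 6**
Reactants: 8
Product: 9, 2-(5,7-dihydroxy-4-oxo-4H-chromen-2-yl)-5-methoxy-1,4-benzoquinone
Conditions: CAN (2.5 equiv), MeCN–H2O (3:1), 0 °C, 10 min
Reagents that add atoms: water (O)
Why: Ceric ammonium nitrate oxidatively demethylates the para 2',5'-dimethoxy pair, which dearomatizes the B ring to the p-quinone and supplies the two carbonyl oxygens from water. The 4'-OMe has no para partner and is retained. The electron-poor 5,7-dihydroxychromone ring should survive.

**Step 7**
Reactants: 4, 7β-hydroxy diene acid (1 equiv); 9, chromonyl-methoxybenzoquinone (1.5 equiv)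
Product: 10, Dichrostachine E
Conditions: CH2Cl2–THF (4:1), BHT (cat.), 13 kbar, 25 °C, 72 h; then preparative HPLC
Reagents that add atoms: none
Why: Proposed new method: a high-pressure, protecting-group-free intermolecular quinone Diels–Alder that forms the C12–C1' quaternary bond and the cyclohexene in one step. The closest known reaction is the high-pressure [4+2] of 2-substituted 5-methoxybenzoquinones with 1-substituted 2-methylbutadienes. The OMe-bearing quinone C=C is a deactivated vinylogous ester, so the diene adds to the chromonyl-bearing C=C. That C1' is β to the free C5' carbonyl, so the nucleophilic diene terminus C12 (next to the methyl-bearing C13) bonds to it. Suprafacial addition makes the ring fusion cis (H-6' and chromonyl syn). Endo approach of the quinone ring to the 12Z diene puts C11 cis to the chromonyl and trans to the C2' carbonyl, as in the target. The decalin gives only modest facial bias on the diene, so the two diastereomeric adducts are separated by HPLC. The quaternary C1' prevents aromatization of the adduct.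

## Compound list
1 | 4-epi-cis-communic acid (labda-8(17),12Z,14-trien-18-oic acid) | C=C1CC[C@@H]2[C@](C)(CCC[C@@]2(C)C(=O)O)[C@H]1C/C=C(/C)C=C | starting material
2 | 7α-hydroxy-labda-8(17),12Z,14-trien-18-oic acid | C=C1[C@H](O)C[C@@H]2[C@](C)(CCC[C@@]2(C)C(=O)O)[C@H]1C/C=C(/C)C=C | intermediate
3 | 7-oxo-labda-8(17),12Z,14-trien-18-oic acid | C=C1C(=O)C[C@@H]2[C@](C)(CCC[C@@]2(C)C(=O)O)[C@H]1C/C=C(/C)C=C | intermediate
4 | 7β-hydroxy-labda-8(17),12Z,14-trien-18-oic acid | C=C1[C@@H](O)C[C@@H]2[C@](C)(CCC[C@@]2(C)C(=O)O)[C@H]1C/C=C(/C)C=C | intermediate
5 | 2,4,6-trihydroxyacetophenone | CC(=O)c1c(O)cc(O)cc1O | starting material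
6 | 2,4,5-trimethoxybenzaldehyde | COc1cc(OC)c(C=O)cc1OC | starting material
7 | (E)-2',4',6'-trihydroxy-2,4,5-trimethoxychalcone | COc1cc(OC)c(/C=C/C(=O)c2c(O)cc(O)cc2O)cc1OC | intermediate
8 | 5,7-dihydroxy-2',4',5'-trimethoxyflavone | COc1cc(OC)c(-c2cc(=O)c3c(O)cc(O)cc3o2)cc1OC | intermediate
9 | 2-(5,7-dihydroxychromon-2-yl)-5-methoxy-1,4-benzoquinone | COC1=CC(=O)C(c2cc(=O)c3c(O)cc(O)cc3o2)=CC1=O | intermediate
10 | Dichrostachine E | C=C1[C@@H](O)C[C@@H]2[C@](C)(CCC[C@@]2(C)C(=O)O)[C@H]1C[C@@H]1C(C)=CC[C@H]2C(=O)C(OC)=CC(=O)[C@@]12c1cc(=O)c2c(O)cc(O)cc2o1 | target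

## Totals
- Total steps: 7.
- Longest linear sequence: 4 steps (Steps 1, 2, 3, 7 from 1; or Steps 4, 5, 6, 7 from 5/6).

## Three steps most likely to fail
1. **Step 7 (Diels–Alder).** The Z-diene has an "inside" C11 substituent and reacts sluggishly. The new bond joins a secondary centre to a quaternary one, and the diene-face selectivity is weak. Fallback: use the more reactive 2-acetyl-5-methoxybenzoquinone as dienophile to give the acetyl-bearing quaternary adduct. Then build the chromone late by acylating the acetyl enolate with a 2-hydroxy-4,6-dialkoxybenzoate and cyclodehydrating.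
2. **Step 1 (SeO2 oxidation).** SeO2 may attack the conjugated diene or C11/C16 instead of C7. Fallback: mask the diene as its Fe(CO)3 complex (Fe2(CO)9), carry out the C7 oxidation, oxidation and Luche reduction sequence, then release the diene with Me3NO. This leaves the diene unexposed to the selenium reagent, and the Z geometry should be retained.
3. **Step 6 (CAN).** Over-oxidation or decomposition of the free 5,7-dihydroxychromone ring. Fallback: build the 2,5-dihydroxy-4-methoxyphenyl flavone instead, starting from 2,5-dihydroxy-4-methoxybenzaldehyde in the chalcone/flavone sequence. Generate the quinone with Ag2O in situ in the presence of diene 4 during the Diels–Alder, which avoids CAN.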